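## Structural features

The target is a 2H-chromen-7(8H)-one. Ring A (C4a, C5, C6, C7, C8, C8a) is a dearomatised acylphloroglucinol: a cyclohexadienone with an enol at C5, the 2-methylbutanoyl group at C6, a ketone at C7 and a gem-dimethyl carbon at C8. Ring B (O1, C2, C3, C4, C4a, C8a) is a 2H-pyran fused to ring A through the C4a=C8a enol-ether bond.

The two stereocentres are seven bonds apart, so neither can steer the other. C2 (R) is a fully substituted carbinol carbon bearing O1, CH3, the 4-methylpent-3-enyl chain and C3. C2′ (R) of the acyl chain sits next to a ketone and can epimerise.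

Fragile groups are the acidic, chelating β-triketone (C5–OH, C6 acyl, C7=O), the trisubstituted side-chain alkene, and the O1–C2 bond. That bond is tertiary, allylic and attached to a vinylogous-ester oxygen, so acid can ionise it and heat or light can open it by retro-oxa-6π; either event erases C2.

The real difficulty is C2 together with the sense of annulation (O1 on C8a beside the gem-dimethyl carbon, not on C5). The customary closure of ring B makes the O1–C2 bond from a planar 1-oxatriene and so leaves C2 uncontrolled.

The feature the key step exploits: the segment O1–C2(CH3)(C6H11)–C3=C4 of ring B is, atom for atom and with the same configuration (priority order O > alkenyl C > CH2 > CH3 in both), the O–C3–C2=C1 unit of (R)-linalool. Ring B is therefore closed at C4–C4a and O1–C8a, the two ring bonds that do not touch C2.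

## Logic of the disconnections

In one sentence: 14 arises by a palladium-catalysed cross-coupling/addition–elimination annulation of 7 with 12.

14 to 13. The O1–C8a bond is cut. It is the only C–O bond of ring B that can be formed without making or breaking a bond at C2. The gain is that the C2 problem shrinks to carrying an existing tertiary alcohol through the synthesis. The forward step needs a leaving group on the future C8a and none on the future C5, a Z alkene between C3 and C4, and basic, non-ionising conditions.

13 to 7 and 12. The C4–C4a bond is cut. It is an sp2–sp2 bond that joins a ring A fragment and a C10 fragment of similar size, so the route becomes convergent. The forward step needs the C–I bond of 7 to react before its vinylogous C–OMe bond, and the alkene geometry of 12 to be transferred intact. Since 13 need not be isolated, this cut and the previous one are one operation (step 6).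

12 to 8 and 9 (through 11 and 10). The ring C=C of 12 (the future C3=C4) and its B–O bond are cut. A temporary boron tether turns the vinyl group of 8 into a Z-alkenylboron unit without touching the carbinol carbon. The gain is that all chirality at C2 comes from the chiral pool. The forward step needs the B–O tether in place before the metathesis catalyst is added, and closure onto the B-vinyl group in preference to the trisubstituted alkene.

7 to 6. The C–I bond is cut. It is needed only as the handle for the coupling, and the carbon concerned is the one CH of the ring. The forward step needs mono-iodination at that carbon.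

6 to 5. The O–CH3 bond is cut. The methoxy group is the leaving group that fixes the annulation regiochemistry. The forward step needs methylation of the one enol oxygen that is not held in the triketone chelate.

5 to 4. The two C–CH3 bonds at the future C8 are cut. This is the alkylative dearomatisation that turns a flat arene into ring A. The two free ring carbons of 4 are equivalent, so only the degree of methylation must be controlled.

4 to 2 and 1 (through 3). The aryl–acyl C–C bond is cut. 2 is symmetric, so only one C-acyl product is possible. The forward step must not epimerise C2′.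

## Other disconnections considered

Alternative 1: The first idea is to cut O1–C2 and C4–C4a: Knoevenagel condensation of 5 with citral to the 1-oxatriene A1, then oxa-6π electrocyclisation. It is the shortest route. However, C2 is born from a trigonal carbon in a thermal pericyclic closure whose only resident stereocentre (C2′) is seven bonds away. No facial bias is expected, so 14 and its C2 epimer A2 should form together and would differ only at a remote centre. The closure can also engage either carbonyl oxygen flanking C4a. The chosen plan never makes a bond at C2 and places the leaving group on one carbon only.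

Alternative 2: Cut the C3=C4 alkene: ring-closing metathesis of the O-linalyl, C-vinyl dienone A3. C2 would again be imported. However, the O1–C8a bond of A3 must be made by intermolecular addition–elimination of a tertiary alkoxide at a carbon flanked by the quaternary C8 and a substituted C4a. In addition, a carbene on the linalyl vinyl group has a competing five-membered closure onto the trisubstituted alkene. The chosen plan forms the hindered C–O bond intramolecularly and keeps metathesis on a simple fragment.

Alternative 3: Dearomatise last: prepare the aromatic chromene A4 in enantioenriched form and finish by double C-methylation at C8. This needs a separate asymmetric chromene synthesis on an electron-rich, polyhydroxylated arene, with phenol protection. It also places the least selective reaction of the sequence (C- against O-methylation, mono against geminal) on the most valuable intermediate under strongly basic conditions. The chosen plan dearomatises early on cheap material and ends with the stereochemically decisive step.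

Key step: step 6

Assumption: 1 and 8 are taken as catalogue compounds of high enantiomeric purity; the enantiomeric purity of 14 at C2 and C2′ cannot exceed theirs.
Remark: 5, 6, 7, 13 and 14 are drawn as the enol tautomer of the target SMILES. Compounds 5–7 and 13 use cyclohexadienone numbering (C1 = future C7, C2 = C6, C3 = C5, C4 = C4a, C5 = C8a, C6 = C8).
Remark: ring B of 14 is expected to hold its configuration in the dark near room temperature, so everything after step 6 is kept cold, dark and free of strong acid.

## Steps

Step 1
Reactants: 1 (R)-2-methylbutanoic acid; 2 phloroglucinol (benzene-1,3,5-triol)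
Product: 4 (2R)-2-methyl-1-(2,4,6-trihydroxyphenyl)butan-1-one, via (R)-2-methylbutanoyl chloride 3 (not isolated)
Conditions: (COCl)2, DMF (cat.), CH2Cl2, 0 °C to rt, evaporation; then 2, AlCl3 (4 equiv), PhNO2/CH2Cl2, rt to 45 °C; aq. HCl
Reagents that add atoms: none
Why: Base-free acid chloride formation avoids the ketene pathway, and Friedel–Crafts acylation of the symmetric triol can give only one C-acyl isomer (any O-acyl product should undergo Fries rearrangement under AlCl3). C2′ is carried over from 1; the moderate temperature is chosen to limit enolisation of the Lewis-acid-bound ketone.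

Step 2
Reactants: 4 (2R)-2-methyl-1-(2,4,6-trihydroxyphenyl)butan-1-one
Product: 5 3,5-dihydroxy-6,6-dimethyl-2-[(2R)-2-methylbutanoyl]cyclohexa-2,4-dien-1-one
Conditions: NaOMe (3 equiv), MeI (2.4 equiv), MeOH, 0 °C to rt; aq. HCl to pH 3
Reagents that add atoms: iodomethane, CI
Why: Alkylative dearomatisation: the phenoxide is C-methylated twice at one of the two equivalent free ring carbons, and the product is stabilised as a vinylogous acid/β-triketone. C2′ should survive because the substrate and product are anions whose acyl α-hydrogen is only weakly acidic.

Step 3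
Reactants: 5 3,5-dihydroxy-6,6-dimethyl-2-[(2R)-2-methylbutanoyl]cyclohexa-2,4-dien-1-one
Product: 6 3-hydroxy-5-methoxy-6,6-dimethyl-2-[(2R)-2-methylbutanoyl]cyclohexa-2,4-dien-1-one
Conditions: TMSCHN2 (1.1 equiv), MeOH/toluene, 0 °C
Reagents that add atoms: (trimethylsilyl)diazomethane, C[Si](C)(C)C=[N+]=[N-]
Why: Diazoalkane O-methylation of a vinylogous acid: the C5 hydroxyl is the only enol not locked in the hydrogen-bonded chelate with the acyl group, so it should be protonating and methylated first, as in the O-methylation of related acylfilicinic acids.

Step 4
Reactants: 6 3-hydroxy-5-methoxy-6,6-dimethyl-2-[(2R)-2-methylbutanoyl]cyclohexa-2,4-dien-1-one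
Product: 7 3-hydroxy-4-iodo-5-methoxy-6,6-dimethyl-2-[(2R)-2-methylbutanoyl]cyclohexa-2,4-dien-1-one
Conditions: NIS (1.05 equiv), CH2Cl2, 0 °C, dark
Reagents that add atoms: N-iodosuccinimide, O=C1CCC(=O)N1I
Why: Electrophilic α-iodination of a β-alkoxy enone: C4 is the only ring CH and is the electron-rich α-carbon of the vinylogous ester. Iodine placed on the fully substituted C2 would be a transferable positive iodine, so C4 is the expected resting place.

Step 5
Reactants: 8 (R)-linalool [(3R)-3,7-dimethylocta-1,6-dien-3-ol]; 9 dibutyl vinylboronate
Product: 12 (R)-5-methyl-5-(4-methylpent-3-en-1-yl)-1,2-oxaborol-2(5H)-ol, via butyl linalyl vinylboronate 10 (not isolated), via 2-butoxy oxaborole 11 (not isolated)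
Conditions: 9 (1.3 equiv), toluene, 50 °C, reduced pressure (n-BuOH removed); then RuCl2(PCy3)2(=CHPh) (first-generation Grubbs catalyst, 5 mol %), CH2Cl2, 40 °C; then H2O/THF, rt
Reagents that add atoms: water, O
Why: Boron-tethered ring-closing metathesis: exchange of one butoxy group for the tertiary alkoxide ties the B-vinyl group to the allylic vinyl group. The carbene is expected to load on the unhindered B-vinyl group and close the five-membered ring faster than it engages the trisubstituted alkene. The ring can only hold a Z alkene and no bond to the carbinol carbon is made or broken, so the R configuration of 8 is kept; water then cleaves the exocyclic B–OBu bond.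

Step 6
Reactants: 7 3-hydroxy-4-iodo-5-methoxy-6,6-dimethyl-2-[(2R)-2-methylbutanoyl]cyclohexa-2,4-dien-1-one; 12 (R)-5-methyl-5-(4-methylpent-3-en-1-yl)-1,2-oxaborol-2(5H)-ol
Product: 14 (2R)-5-hydroxy-2,8,8-trimethyl-6-[(2R)-2-methylbutanoyl]-2-(4-methylpent-3-en-1-yl)-2H-chromen-7(8H)-one (target), via (Z)-alkenyl carbinol 13 (not isolated)
Conditions: Pd(OAc)2 (5 mol %), SPhos (10 mol %), K3PO4 (3 equiv), THF/H2O (20:1), 40 °C, dark; aq. NaH2PO4, 0 °C
Reagents that add atoms: none
Why: Zerovalent palladium formed from Pd(OAc)2/SPhos inserts into the C4–I bond of 7; transmetalation from the hydroxyboronate of 12 and reductive elimination (a Suzuki–Miyaura coupling of a cyclic alkenylboronic half ester) give 13, whose tertiary hydroxyl is released with the Z geometry fixed by the former five-membered ring. The alkoxide then adds to the methoxy-bearing carbon (future C8a) and expels methoxide, a vinylogous transesterification of a β-alkoxy enone, which is the closest known reaction type. This closes ring B by a 6-endo-trig addition–elimination. No stereocentre is created: C2 keeps the configuration of 8 because none of its four bonds is made or broken and neither a cation nor an oxatriene lies on the path. C2′ should not enolise because the β-triketone is present as its delocalised anion. Chemoselectivity follows from the much faster oxidative addition of the C–I bond compared with the vinylogous C–OMe bond. Regioselectivity (O1 on C8a, not on C5) is secured because only that carbon carries a leaving group while the other flanking carbon is an enolate. The hindered C–O bond can form because the cis alkene holds the alkoxide within bonding distance of C8a.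

## Compound list

1 | (R)-2-methylbutanoic acid | CC[C@@H](C)C(=O)O | starting material
2 | phloroglucinol (benzene-1,3,5-triol) | Oc1cc(O)cc(O)c1 | starting material
3 | (R)-2-methylbutanoyl chloride | CC[C@@H](C)C(=O)Cl | intermediate
4 | (2R)-2-methyl-1-(2,4,6-trihydroxyphenyl)butan-1-one | CC[C@@H](C)C(=O)c1c(O)cc(O)cc1O | intermediate
5 | 3,5-dihydroxy-6,6-dimethyl-2-[(2R)-2-methylbutanoyl]cyclohexa-2,4-dien-1-one | CC[C@@H](C)C(=O)C1=C(O)C=C(O)C(C)(C)C1=O | intermediate
6 | 3-hydroxy-5-methoxy-6,6-dimethyl-2-[(2R)-2-methylbutanoyl]cyclohexa-2,4-dien-1-one | CC[C@@H](C)C(=O)C1=C(O)C=C(OC)C(C)(C)C1=O | intermediate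
7 | 3-hydroxy-4-iodo-5-methoxy-6,6-dimethyl-2-[(2R)-2-methylbutanoyl]cyclohexa-2,4-dien-1-one | CC[C@@H](C)C(=O)C1=C(O)C(I)=C(OC)C(C)(C)C1=O | intermediate
8 | (R)-linalool, (3R)-3,7-dimethylocta-1,6-dien-3-ol | C=C[C@](C)(O)CCC=C(C)C | starting material
9 | dibutyl vinylboronate | C=CB(OCCCC)OCCCC | starting material
10 | butyl (3R)-3,7-dimethylocta-1,6-dien-3-yl vinylboronate | C=CB(OCCCC)O[C@](C)(CCC=C(C)C)C=C | intermediate
11 | (R)-2-butoxy-5-methyl-5-(4-methylpent-3-en-1-yl)-2,5-dihydro-1,2-oxaborole | CCCCOB1O[C@](C)(CCC=C(C)C)C=C1 | intermediate
12 | (R)-5-methyl-5-(4-methylpent-3-en-1-yl)-1,2-oxaborol-2(5H)-ol | OB1O[C@](C)(CCC=C(C)C)C=C1 | intermediate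
13 | 3-hydroxy-4-[(1Z,3R)-3-hydroxy-3,7-dimethylocta-1,6-dien-1-yl]-5-methoxy-6,6-dimethyl-2-[(2R)-2-methylbutanoyl]cyclohexa-2,4-dien-1-one | CC[C@@H](C)C(=O)C1=C(O)C(/C=C\[C@](C)(O)CCC=C(C)C)=C(OC)C(C)(C)C1=O | intermediate
14 | (2R)-5-hydroxy-2,8,8-trimethyl-6-[(2R)-2-methylbutanoyl]-2-(4-methylpent-3-en-1-yl)-2H-chromen-7(8H)-one | CC[C@@H](C)C(=O)C1=C(O)C2=C(O[C@](C)(CCC=C(C)C)C=C2)C(C)(C)C1=O | target

## Step count and least certain steps

Total step count: 6. Longest linear sequence: 5 (steps 1, 2, 3, 4 and 6); step 5 is a one-step branch.

Step 6 (key step). Three processes could spoil it: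
- Slow transmetalation or reductive elimination at an iodide flanked on both sides, which would let protodeiodination and protodeboronation compete.
- Hydrolytic loss of the methoxy leaving group before ring closure, leaving an enolate that no longer accepts the alkoxide.
- Erosion of C2 through ionisation of the allylic O1–C2 bond of the product by zerovalent palladium, or through reversible oxa-6π ring opening if the mixture is heated or exposed to light.

Fallback (stepwise, with a palladium-free ring closure): it sets out from 7 and geraniol and comes back to the route at 13. Sharpless asymmetric epoxidation of geraniol (Ti(OiPr)4, D-(−)-diethyl tartrate, t-BuOOH, CH2Cl2, −20 °C) should give (2R,3R)-2,3-epoxygeraniol F1. Appel chlorination (PPh3, CCl4, NaHCO3) gives the epoxy chloride (2S,3R)-2-(chloromethyl)-3-methyl-3-(4-methylpent-3-en-1-yl)oxirane F2. Double elimination with n-BuLi (3 equiv, THF, −40 °C) opens the epoxide and forms the alkyne without touching the carbinol carbon, giving (R)-3,7-dimethyloct-6-en-1-yn-3-ol F3. Sonogashira coupling of F3 with 7 (Pd(PPh3)2Cl2, CuI, i-Pr2NH, THF, rt), which tolerates the crowded iodide better because the partner is linear, gives the alkynyl dienone 3-hydroxy-4-[(3R)-3-hydroxy-3,7-dimethyloct-6-en-1-yn-1-yl]-5-methoxy-6,6-dimethyl-2-[(2R)-2-methylbutanoyl]cyclohexa-2,4-dien-1-one F4. Semi-hydrogenation over Pd/CaCO3 poisoned with Pb(OAc)2 and quinoline (Lindlar catalyst, H2, EtOAc) gives isolated 13. NaH in THF at 0 °C then closes ring B to 14 with no palladium present.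

Step 5. Incomplete tethering would leave free 8 in the flask, and its own vinyl group can undergo fast ring closure onto the trisubstituted alkene. Loading of the carbene on the linalyl vinyl group of 10 would open the same competing five-membered closure.

Fallback: it sets out from the alkyne (R)-3,7-dimethyloct-6-en-1-yn-3-ol F3 (made as described for step 6) and comes back at 12. Z-selective anti-Markovnikov hydroboration with pinacolborane ([Rh(cod)Cl]2, P(i-Pr)3, Et3N, cyclohexane, rt) proceeds through a rhodium vinylidene and places boron cis to the carbinol carbon, giving (R,Z)-3,7-dimethyl-1-(4,4,5,5-tetramethyl-1,3,2-dioxaborolan-2-yl)octa-1,6-dien-3-ol F5. Oxidative removal of the pinacol unit (NaIO4, NH4OAc, acetone/H2O) lets the γ-hydroxyl close onto boron to give 12.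

Step 3. Methylation at a chelated enol oxygen, or at carbon, would put the leaving group on the wrong atom and misdirect the annulation.

Fallback: it sets out from 4 and comes back at 6, bypassing 5. O-Methylation of 4 with Me2SO4 (1 equiv) and K2CO3 in acetone is directed to the para hydroxyl, the only one not hydrogen-bonded to the ketone, and gives (2R)-1-(2,6-dihydroxy-4-methoxyphenyl)-2-methylbutan-1-one F6. Alkylative dearomatisation (MeI, NaOMe, MeOH) at either of the two equivalent free ring carbons then gives 6. The oxygen atoms are thus told apart on the aromatic ring, where chelation makes it easy.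

Step 1. Enolisation of the Lewis-acid-bound ketone or of the acylating agent could partly epimerise C2′, and O-acylation could compete.

Fallback: it sets out from 2 and 3 and comes back at 4. Protection of 2 (MOMCl, i-Pr2NEt) gives 1,3,5-tris(methoxymethoxy)benzene F7. Treatment of 3 with N,O-dimethylhydroxylamine hydrochloride and pyridine gives the Weinreb amide (R)-N-methoxy-N,2-dimethylbutanamide F8. Lithiation of F7 between two ether groups (n-BuLi, THF, 0 °C) and addition to F8 gives (2R)-2-methyl-1-[2,4,6-tris(methoxymethoxy)phenyl]butan-1-one F9; the ketone is released only on work-up from a stable chelate. HCl in MeOH at rt removes the protecting groups to give 4.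

## Further compounds

F1 | step 6 | (2R,3R)-2,3-epoxygeraniol, [(2R,3R)-3-methyl-3-(4-methylpent-3-en-1-yl)oxiran-2-yl]methanol | C[C@]1(CCC=C(C)C)O[C@@H]1CO
F2 | step 6 | (2S,3R)-2-(chloromethyl)-3-methyl-3-(4-methylpent-3-en-1-yl)oxirane | C[C@]1(CCC=C(C)C)O[C@@H]1CCl
F3 | step 6 | (R)-3,7-dimethyloct-6-en-1-yn-3-ol | C#C[C@](C)(O)CCC=C(C)C
F4 | step 6 | 3-hydroxy-4-[(3R)-3-hydroxy-3,7-dimethyloct-6-en-1-yn-1-yl]-5-methoxy-6,6-dimethyl-2-[(2R)-2-methylbutanoyl]cyclohexa-2,4-dien-1-one | CC[C@@H](C)C(=O)C1=C(O)C(C#C[C@](C)(O)CCC=C(C)C)=C(OC)C(C)(C)C1=O
F5 | step 5 | (R,Z)-3,7-dimethyl-1-(4,4,5,5-tetramethyl-1,3,2-dioxaborolan-2-yl)octa-1,6-dien-3-ol | CC1(C)OB(/C=C\[C@](C)(O)CCC=C(C)C)OC1(C)C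
F6 | step 3 | (2R)-1-(2,6-dihydroxy-4-methoxyphenyl)-2-methylbutan-1-one | CC[C@@H](C)C(=O)c1c(O)cc(OC)cc1O
F7 | step 1 | 1,3,5-tris(methoxymethoxy)benzene | COCOc1cc(OCOC)cc(OCOC)c1
F8 | step 1 | (R)-N-methoxy-N,2-dimethylbutanamide | CC[C@@H](C)C(=O)N(C)OC
F9 | step 1 | (2R)-2-methyl-1-[2,4,6-tris(methoxymethoxy)phenyl]butan-1-one | CC[C@@H](C)C(=O)c1c(OCOC)cc(OCOC)cc1OCOC
A1 | alternative 1 | 3-hydroxy-2-[(2E)-3,7-dimethylocta-2,6-dien-1-ylidene]-6,6-dimethyl-4-[(2R)-2-methylbutanoyl]cyclohex-3-ene-1,5-dione | CC[C@@H](C)C(=O)C1=C(O)C(=C/C=C(\C)CCC=C(C)C)C(=O)C(C)(C)C1=O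
A2 | alternative 1 | (2S)-5-hydroxy-2,8,8-trimethyl-6-[(2R)-2-methylbutanoyl]-2-(4-methylpent-3-en-1-yl)-2H-chromen-7(8H)-one | CC[C@@H](C)C(=O)C1=C(O)C2=C(O[C@@](C)(CCC=C(C)C)C=C2)C(C)(C)C1=O
A3 | alternative 2 | 5-{[(3R)-3,7-dimethylocta-1,6-dien-3-yl]oxy}-4-ethenyl-3-hydroxy-6,6-dimethyl-2-[(2R)-2-methylbutanoyl]cyclohexa-2,4-dien-1-one | CC[C@@H](C)C(=O)C1=C(O)C(C=C)=C(O[C@](C)(CCC=C(C)C)C=C)C(C)(C)C1=O
A4 | alternative 3 | (2R)-1-[(2R)-5,7-dihydroxy-2-methyl-2-(4-methylpent-3-en-1-yl)-2H-chromen-6-yl]-2-methylbutan-1-one | CC[C@@H](C)C(=O)c1c(O)cc2O[C@](C)(CCC=C(C)C)C=Cc2c1O
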